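**Plan**

1. Retrosynthesis: the benzyl and silyl groups are removed and the C4 carbonyl is returned to a carbinol. Ring C is then cut at the aryl ether bond O1–C8a, giving an anti-1,3-diol with an ortho-bromoaryl group. The chain is cut at C3–C4, through the 1,3-diketone, into a ring B methyl ester and a ring A methyl ketone. The dimethylpyran ring fused to ring B (ring D) goes back to an aryl propargyl ether.
2. Forward: ring D is built first on methyl 3,4-dihydroxybenzoate (steps 1–3) and oxygenated (steps 4–6). The three-carbon chain is joined by Claisen condensation (step 8), and ring C closes last (step 10).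
3. Enabling feature: ring C contains the aryl ether bond O1–C8a, and C2 and C4 are 1,3-related oxygen-bearing carbons. Both therefore come from one 1,3-diketone, and closure at O1–C8a breaks no bond of the base-labile C2 stereocentre.
4. Stereochemistry: the ring D carbinols come from Jacobsen epoxidation with the (R,R) catalyst and invertive hydrolysis at the benzylic carbon. C2 comes from ruthenium transfer hydrogenation with the (S,S)-TsDPEN ligand and is carried through the ring closure with retention.

Key step: step 10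

Abbreviations: Bn = benzyl, TBS = tert-butyldimethylsilyl. Chromane numbering is used for the ring B/D unit, flavanone numbering for rings A and C.

Remark: diketone 12 is drawn in the diketo form although it should exist mainly as its enol, and the first hydride transfer of step 9 is taken to occur at the less hindered ring B carbonyl.

**Step 1**
Reactants: 1 methyl 3,4-dihydroxybenzoate; 2 3-chloro-3-methylbut-1-yne
Product: 3 methyl 3-hydroxy-4-[(2-methylbut-3-yn-2-yl)oxy]benzoate
Conditions: K2CO3 (1.1 equiv), KI, CuI (cat.), acetone, 55 °C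
Reagents that add atoms: none
Why: Copper-assisted Williamson-type propargylic etherification, in which the 4-hydroxyl, para to the ester and the more acidic phenol, is the one deprotonated by one equivalent of carbonate and should take up the tertiary propargyl group.

**Step 2**
Reactants: 3 methyl 3-hydroxy-4-[(2-methylbut-3-yn-2-yl)oxy]benzoate
Product: 4 methyl 3-(benzyloxy)-4-[(2-methylbut-3-yn-2-yl)oxy]benzoate
Conditions: BnBr, K2CO3, DMF, 23 °C
Reagents that add atoms: benzyl bromide, BrCc1ccccc1
Why: Williamson ether synthesis on the remaining phenol, which removes the free ortho hydroxyl before the thermal step.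

**Step 3**
Reactants: 4 methyl 3-(benzyloxy)-4-[(2-methylbut-3-yn-2-yl)oxy]benzoate
Product: 6 methyl 8-(benzyloxy)-2,2-dimethyl-2H-chromene-6-carboxylate, via allenylphenol 5 (not isolated)
Conditions: PhNEt2, 190 °C
Reagents that add atoms: none
Why: Aromatic propargyl Claisen rearrangement onto the only free ortho position of the ether oxygen gives allenylphenol 5, whose 1,5-hydrogen shift and oxa-6π electrocyclisation should close ring D as the 2,2-dimethylchromene.

**Step 4**
Reactants: 6 methyl 8-(benzyloxy)-2,2-dimethyl-2H-chromene-6-carboxylate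
Product: 7 methyl (3R,4R)-8-(benzyloxy)-3,4-epoxy-2,2-dimethylchromane-6-carboxylate
Conditions: (R,R)-N,N'-bis(3,5-di-tert-butylsalicylidene)-1,2-cyclohexanediaminomanganese chloride (5 mol%), 4-phenylpyridine N-oxide, aq. NaOCl (pH 11.3), CH2Cl2, 0 °C
Reagents that add atoms: sodium hypochlorite, [Na+].[O-]Cl
Why: Jacobsen epoxidation, for which 2,2-dimethylchromenes with an electron-poor arene are a privileged cis-alkene class; the (R,R) salen ligand should direct oxygen transfer to the face that gives the (3R,4R) epoxide.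

**Step 5**
Reactants: 7 methyl (3R,4R)-8-(benzyloxy)-3,4-epoxy-2,2-dimethylchromane-6-carboxylate
Product: 8 methyl (3R,4S)-8-(benzyloxy)-3,4-dihydroxy-2,2-dimethylchromane-6-carboxylate
Conditions: HClO4 (cat.), THF/H2O, 0 to 23 °C
Reagents that add atoms: water, O
Why: Acid-catalysed epoxide hydrolysis in which water attacks the benzylic C4 with inversion while the C3–O bond stays intact, so the trans (3R,4S) diol should result; the ester para to the ring oxygen damps benzylic cation character and so favours the invertive pathway.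

**Step 6**
Reactants: 8 methyl (3R,4S)-8-(benzyloxy)-3,4-dihydroxy-2,2-dimethylchromane-6-carboxylate
Product: 9 methyl (3R,4S)-8-(benzyloxy)-3,4-bis[(tert-butyldimethylsilyl)oxy]-2,2-dimethylchromane-6-carboxylate
Conditions: TBSOTf (3 equiv), 2,6-lutidine, CH2Cl2, 0 to 23 °C
Reagents that add atoms: tert-butyldimethylsilyl trifluoromethanesulfonate, CC(C)(C)[Si](C)(C)OS(=O)(=O)C(F)(F)F
Why: Silyl ether formation with the silyl triflate, which is reactive enough for the hindered C3 hydroxyl next to the quaternary carbon, masks both alcohols against the strong base and the palladium alkoxide chemistry to come.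

**Step 7**
Reactants: 10 1-(2-bromo-4-hydroxyphenyl)ethan-1-one
Product: 11 1-[4-(benzyloxy)-2-bromophenyl]ethan-1-one
Conditions: BnBr, K2CO3, acetone, 56 °C
Reagents that add atoms: benzyl bromide, BrCc1ccccc1
Why: Williamson ether synthesis on an acidic para-acyl phenol, giving the ring A methyl ketone with the bromide ortho to the acyl group.

**Step 8**
Reactants: 9 methyl (3R,4S)-8-(benzyloxy)-3,4-bis[(tert-butyldimethylsilyl)oxy]-2,2-dimethylchromane-6-carboxylate; 11 1-[4-(benzyloxy)-2-bromophenyl]ethan-1-one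
Product: 12 1-[(3R,4S)-8-(benzyloxy)-3,4-bis[(tert-butyldimethylsilyl)oxy]-2,2-dimethylchroman-6-yl]-3-[4-(benzyloxy)-2-bromophenyl]propane-1,3-dione
Conditions: NaH (3 equiv), THF, 65 °C, slow addition of 11; then AcOH
Reagents that add atoms: none
Why: Crossed Claisen condensation in which the sodium enolate of methyl ketone 11 acylates at the non-enolisable aryl ester 9, driven to completion by formation of the stabilised diketonate.

**Step 9**
Reactants: 12 1-[(3R,4S)-8-(benzyloxy)-3,4-bis[(tert-butyldimethylsilyl)oxy]-2,2-dimethylchroman-6-yl]-3-[4-(benzyloxy)-2-bromophenyl]propane-1,3-dione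
Product: 14 (1S,3S)-1-[(3R,4S)-8-(benzyloxy)-3,4-bis[(tert-butyldimethylsilyl)oxy]-2,2-dimethylchroman-6-yl]-3-[4-(benzyloxy)-2-bromophenyl]propane-1,3-diol, via hydroxy ketone 13 (not isolated)
Conditions: RuCl(p-cymene)[(S,S)-TsDPEN] (3 mol%), HCO2H/Et3N (5:2), CH2Cl2, 35 °C
Reagents that add atoms: none
Why: Noyori asymmetric transfer hydrogenation performed twice in one flask, each aryl ketone being reduced under catalyst control by the (S,S)-configured ruthenium hydride to the (S) carbinol, which should give the anti (1S,3S) diol; only the ring B carbinol (the future C2) has to be of high purity, because the other is oxidised in step 11.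

**Step 10**
Reactants: 14 (1S,3S)-1-[(3R,4S)-8-(benzyloxy)-3,4-bis[(tert-butyldimethylsilyl)oxy]-2,2-dimethylchroman-6-yl]-3-[4-(benzyloxy)-2-bromophenyl]propane-1,3-diol
Product: 15 (2S,4S)-7-(benzyloxy)-2-[(3R,4S)-8-(benzyloxy)-3,4-bis[(tert-butyldimethylsilyl)oxy]-2,2-dimethylchroman-6-yl]chroman-4-ol (2,4-cis)
Conditions: Pd(OAc)2 (5 mol%), rac-2-(di-tert-butylphosphino)-1,1'-binaphthyl (7 mol%), Cs2CO3 (1.5 equiv), toluene, 70 °C
Reagents that add atoms: none
Why: Zerovalent palladium, formed in the flask from Pd(OAc)2 and the phosphine, inserts into the aryl C–Br bond, carbonate exchanges bromide on divalent palladium for the alkoxide of the ring B carbinol, and C–O reductive elimination from the seven-membered oxapalladacycle forms O1–C8a. The closest known reaction type is the intramolecular Buchwald–Hartwig etherification of aryl bromides by secondary alcohols, which is established to preserve the configuration of the carbinol. Ring C closes as a six-membered ring by attack of the tethered alkoxide on the aryl carbon, formally a 6-exo-trig closure carried out through reductive elimination. No stereocentre is created: the C2–O bond is never broken, so the (S) configuration from step 9 is retained, and C4 is a spectator. The step needs selectivity between the two hydroxyls and against beta-hydride elimination; ring size secures the first, since the C4 hydroxyl could only close a four-membered ring, and the bulky electron-rich phosphine secures the second by speeding reductive elimination. Because C4 is still a carbinol, the retro-aldol and E1cB pathways open to a beta-oxygenated ketone under Cs2CO3 are not available.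

**Step 11**
Reactants: 15 (2S,4S)-7-(benzyloxy)-2-[(3R,4S)-8-(benzyloxy)-3,4-bis[(tert-butyldimethylsilyl)oxy]-2,2-dimethylchroman-6-yl]chroman-4-ol
Product: 16 (2S)-7-(benzyloxy)-2-[(3R,4S)-8-(benzyloxy)-3,4-bis[(tert-butyldimethylsilyl)oxy]-2,2-dimethylchroman-6-yl]chroman-4-one
Conditions: Dess–Martin periodinane, CH2Cl2, 0 to 23 °C
Reagents that add atoms: none
Why: Dess–Martin oxidation of the benzylic carbinol under essentially neutral conditions, which should give the flavanone without enolisation or ring opening and so leave C2 untouched; either C4 epimer converges here.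

**Step 12**
Reactants: 16 (2S)-7-(benzyloxy)-2-[(3R,4S)-8-(benzyloxy)-3,4-bis[(tert-butyldimethylsilyl)oxy]-2,2-dimethylchroman-6-yl]chroman-4-one
Product: 17 (2S)-7-(benzyloxy)-2-[(3R,4S)-8-(benzyloxy)-3,4-dihydroxy-2,2-dimethylchroman-6-yl]chroman-4-one
Conditions: HF·pyridine, pyridine, THF, 0 to 23 °C
Reagents that add atoms: none
Why: Fluoride-mediated desilylation under mildly acidic buffered conditions, chosen because a basic fluoride source could open the flavanone by E1cB to the chalcone and racemise C2.

**Step 13**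
Reactants: 17 (2S)-7-(benzyloxy)-2-[(3R,4S)-8-(benzyloxy)-3,4-dihydroxy-2,2-dimethylchroman-6-yl]chroman-4-one
Product: 18 (2S)-7-hydroxy-2-[(3R,4S)-3,4,8-trihydroxy-2,2-dimethylchroman-6-yl]chroman-4-one (CNP0281318.3)
Conditions: H2 (1 atm), 10% Pd on carbon, EtOAc, 23 °C
Reagents that add atoms: none
Why: Catalytic hydrogenolysis of the two aryl benzyl ethers, which in neutral ethyl acetate should be much faster than cleavage of the secondary benzylic C–O bonds at C2 of ring C and C4 of ring D or reduction of the aryl ketone.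

**Compound list**

1 | methyl 3,4-dihydroxybenzoate | COC(=O)c1ccc(O)c(O)c1 | starting material
2 | 3-chloro-3-methylbut-1-yne | CC(C)(Cl)C#C | starting material
3 | methyl 3-hydroxy-4-[(2-methylbut-3-yn-2-yl)oxy]benzoate | COC(=O)c1ccc(OC(C)(C)C#C)c(O)c1 | intermediate
4 | methyl 3-(benzyloxy)-4-[(2-methylbut-3-yn-2-yl)oxy]benzoate | COC(=O)c1ccc(OC(C)(C)C#C)c(OCc2ccccc2)c1 | intermediate
5 | methyl 3-(benzyloxy)-4-hydroxy-5-(3-methylbuta-1,2-dien-1-yl)benzoate (allenylphenol) | COC(=O)c1cc(OCc2ccccc2)c(O)c(C=C=C(C)C)c1 | intermediate (not isolated)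
6 | methyl 8-(benzyloxy)-2,2-dimethyl-2H-chromene-6-carboxylate | COC(=O)c1cc2C=CC(C)(C)Oc2c(OCc3ccccc3)c1 | intermediate
7 | methyl (3R,4R)-8-(benzyloxy)-3,4-epoxy-2,2-dimethylchromane-6-carboxylate | COC(=O)c1cc(OCc2ccccc2)c2OC(C)(C)[C@@H]3O[C@@H]3c2c1 | intermediate
8 | methyl (3R,4S)-8-(benzyloxy)-3,4-dihydroxy-2,2-dimethylchromane-6-carboxylate (trans diol) | CC1(C)Oc2c(OCc3ccccc3)cc(C(=O)OC)cc2[C@H](O)[C@H]1O | intermediate
9 | methyl (3R,4S)-8-(benzyloxy)-3,4-bis[(tert-butyldimethylsilyl)oxy]-2,2-dimethylchromane-6-carboxylate | CC1(C)Oc2c(OCc3ccccc3)cc(C(=O)OC)cc2[C@H](O[Si](C)(C)C(C)(C)C)[C@H]1O[Si](C)(C)C(C)(C)C | intermediate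
10 | 1-(2-bromo-4-hydroxyphenyl)ethan-1-one | CC(=O)c1ccc(O)cc1Br | starting material
11 | 1-[4-(benzyloxy)-2-bromophenyl]ethan-1-one | CC(=O)c1ccc(OCc2ccccc2)cc1Br | intermediate
12 | 1-[(3R,4S)-8-(benzyloxy)-3,4-bis[(tert-butyldimethylsilyl)oxy]-2,2-dimethylchroman-6-yl]-3-[4-(benzyloxy)-2-bromophenyl]propane-1,3-dione | CC1(C)Oc2c(OCc3ccccc3)cc(C(=O)CC(=O)c3ccc(OCc4ccccc4)cc3Br)cc2[C@H](O[Si](C)(C)C(C)(C)C)[C@H]1O[Si](C)(C)C(C)(C)C | intermediate
13 | (3S)-1-[4-(benzyloxy)-2-bromophenyl]-3-[(3R,4S)-8-(benzyloxy)-3,4-bis[(tert-butyldimethylsilyl)oxy]-2,2-dimethylchroman-6-yl]-3-hydroxypropan-1-one (hydroxy ketone) | CC1(C)Oc2c(OCc3ccccc3)cc([C@@H](O)CC(=O)c3ccc(OCc4ccccc4)cc3Br)cc2[C@H](O[Si](C)(C)C(C)(C)C)[C@H]1O[Si](C)(C)C(C)(C)C | intermediate (not isolated)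
14 | (1S,3S)-1-[(3R,4S)-8-(benzyloxy)-3,4-bis[(tert-butyldimethylsilyl)oxy]-2,2-dimethylchroman-6-yl]-3-[4-(benzyloxy)-2-bromophenyl]propane-1,3-diol (anti diol) | CC1(C)Oc2c(OCc3ccccc3)cc([C@@H](O)C[C@H](O)c3ccc(OCc4ccccc4)cc3Br)cc2[C@H](O[Si](C)(C)C(C)(C)C)[C@H]1O[Si](C)(C)C(C)(C)C | intermediate
15 | (2S,4S)-7-(benzyloxy)-2-[(3R,4S)-8-(benzyloxy)-3,4-bis[(tert-butyldimethylsilyl)oxy]-2,2-dimethylchroman-6-yl]chroman-4-ol (2,4-cis) | CC1(C)Oc2c(OCc3ccccc3)cc([C@@H]3C[C@H](O)c4ccc(OCc5ccccc5)cc4O3)cc2[C@H](O[Si](C)(C)C(C)(C)C)[C@H]1O[Si](C)(C)C(C)(C)C | intermediate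
16 | (2S)-7-(benzyloxy)-2-[(3R,4S)-8-(benzyloxy)-3,4-bis[(tert-butyldimethylsilyl)oxy]-2,2-dimethylchroman-6-yl]chroman-4-one | CC1(C)Oc2c(OCc3ccccc3)cc([C@@H]3CC(=O)c4ccc(OCc5ccccc5)cc4O3)cc2[C@H](O[Si](C)(C)C(C)(C)C)[C@H]1O[Si](C)(C)C(C)(C)C | intermediate
17 | (2S)-7-(benzyloxy)-2-[(3R,4S)-8-(benzyloxy)-3,4-dihydroxy-2,2-dimethylchroman-6-yl]chroman-4-one | CC1(C)Oc2c(OCc3ccccc3)cc([C@@H]3CC(=O)c4ccc(OCc5ccccc5)cc4O3)cc2[C@H](O)[C@H]1O | intermediate
18 | (2S)-7-hydroxy-2-[(3R,4S)-3,4,8-trihydroxy-2,2-dimethylchroman-6-yl]chroman-4-one | CC1(C)Oc2c(O)cc([C@@H]3CC(=O)c4ccc(O)cc4O3)cc2[C@H](O)[C@H]1O | target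

**Step count**

Total steps: 13. Longest linear sequence: 12 steps (steps 1–6 and 8–13, from compound 1).

**Steps most likely to fail**

Step 10. After oxidative addition the palladium alkoxide may undergo beta-hydride elimination, which would consume the bromide and oxidise a carbinol, or the neighbouring C4 alkoxide may chelate palladium and stall turnover. The fallback closes ring C at O1–C2 by oxa-Michael addition instead. It sets out from ester 9, which DIBAL-H (CH2Cl2, −78 °C) should reduce to [(3R,4S)-8-(benzyloxy)-3,4-bis[(tert-butyldimethylsilyl)oxy]-2,2-dimethylchroman-6-yl]methanol F1. MnO2 (CH2Cl2) then gives (3R,4S)-8-(benzyloxy)-3,4-bis[(tert-butyldimethylsilyl)oxy]-2,2-dimethylchromane-6-carbaldehyde F2. Claisen–Schmidt condensation of F2 with purchased 1-[4-(benzyloxy)-2-hydroxyphenyl]ethan-1-one (KOH, EtOH, 23 °C) should give (E)-1-[4-(benzyloxy)-2-hydroxyphenyl]-3-[(3R,4S)-8-(benzyloxy)-3,4-bis[(tert-butyldimethylsilyl)oxy]-2,2-dimethylchroman-6-yl]prop-2-en-1-one F3. Its intramolecular oxa-Michael addition (NaOAc, EtOH, reflux, or a quinine- or quinidine-derived bifunctional thiourea, whichever leads to the (2S) flavanone, to bias the face) closes ring C. Because the ring D centres are already fixed, the two C2 epimers are diastereomers; they should be separable by chromatography, and the unwanted one can be re-equilibrated through the chalcone. The (2S) epimer is compound 16, where the route is rejoined.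

Step 9. The second hydride transfer, to the hindered ortho-bromoaryl ketone, may stall or proceed with poor diastereocontrol, and long exposure to formic acid risks loss of the benzylic silyl ether. The fallback sets out from diketone 12: the transfer hydrogenation is stopped after the first reduction (lower temperature, limited formic acid) and hydroxy ketone 13 is isolated. A hydroxyl-directed Evans–Saksena reduction (Me4NBH(OAc)3, MeCN/AcOH, −30 °C) then delivers hydride intramolecularly through a chair-like six-membered transition state and should give the anti diol 14, where the route is rejoined. No compound outside the list is made (F0).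

Step 8. The electron-rich ester, deactivated by the para ring oxygen, may resist acylation so that the ketone enolate self-condenses instead. The fallback raises the electrophilicity of the acyl donor. It sets out from ester 9, which LiOH (THF/MeOH/H2O, 50 °C) should hydrolyse to (3R,4S)-8-(benzyloxy)-3,4-bis[(tert-butyldimethylsilyl)oxy]-2,2-dimethylchromane-6-carboxylic acid F4. Carbonyldiimidazole (THF, 23 °C) converts this into 1-{[(3R,4S)-8-(benzyloxy)-3,4-bis[(tert-butyldimethylsilyl)oxy]-2,2-dimethylchroman-6-yl]carbonyl}imidazole F5. C-Acylation of the lithium enolate of 11 (LiHMDS, 2.2 equiv, THF, −78 °C) with F5 returns to diketone 12.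

**Further compounds**

F1 | step 10 | [(3R,4S)-8-(benzyloxy)-3,4-bis[(tert-butyldimethylsilyl)oxy]-2,2-dimethylchroman-6-yl]methanol | CC1(C)Oc2c(OCc3ccccc3)cc(CO)cc2[C@H](O[Si](C)(C)C(C)(C)C)[C@H]1O[Si](C)(C)C(C)(C)C
F2 | step 10 | (3R,4S)-8-(benzyloxy)-3,4-bis[(tert-butyldimethylsilyl)oxy]-2,2-dimethylchromane-6-carbaldehyde | CC1(C)Oc2c(OCc3ccccc3)cc(C=O)cc2[C@H](O[Si](C)(C)C(C)(C)C)[C@H]1O[Si](C)(C)C(C)(C)C
F3 | step 10 | (E)-1-[4-(benzyloxy)-2-hydroxyphenyl]-3-[(3R,4S)-8-(benzyloxy)-3,4-bis[(tert-butyldimethylsilyl)oxy]-2,2-dimethylchroman-6-yl]prop-2-en-1-one | CC1(C)Oc2c(OCc3ccccc3)cc(/C=C/C(=O)c3ccc(OCc4ccccc4)cc3O)cc2[C@H](O[Si](C)(C)C(C)(C)C)[C@H]1O[Si](C)(C)C(C)(C)C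
F0 | step 9 | none | none
F4 | step 8 | (3R,4S)-8-(benzyloxy)-3,4-bis[(tert-butyldimethylsilyl)oxy]-2,2-dimethylchromane-6-carboxylic acid | CC1(C)Oc2c(OCc3ccccc3)cc(C(=O)O)cc2[C@H](O[Si](C)(C)C(C)(C)C)[C@H]1O[Si](C)(C)C(C)(C)C
F5 | step 8 | 1-{[(3R,4S)-8-(benzyloxy)-3,4-bis[(tert-butyldimethylsilyl)oxy]-2,2-dimethylchroman-6-yl]carbonyl}imidazole | CC1(C)Oc2c(OCc3ccccc3)cc(C(=O)n3ccnc3)cc2[C@H](O[Si](C)(C)C(C)(C)C)[C@H]1O[Si](C)(C)C(C)(C)C
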